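The data were computed on assumed constants, and the scatter is random.

Over 4.0 d the substrate fell to 8.0%, 7.2%, 8.0% and 7.8% in the earlier runs, so I took its loss as independent of both nucleophiles. The target did move with both charges, and I had to decide which nucleophile to hold back in the next run.

| setting | Wednesday's | Friday's | Saturday's | Thursday's | maple | elm | alder | larch |
|---|---|---|---|---|---|---|---|---|
| substrate | 0.25 M | 0.25 M | 0.25 M | 0.25 M | 0.25 M | 0.25 M | 0.25 M | 0.25 M |
| first nucleophile | 0.90 equiv | 0.90 equiv | 0.90 equiv | 0.45 equiv | 0.900 equiv | 0.900 equiv | 0.900 equiv | 0.900 equiv (fed, over 3.20 d) |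
| second nucleophile | 1 equiv | 0.67 equiv | 1.5 equiv | 1 equiv | 1.00 equiv | 1.00 equiv | 1.00 equiv (fed, over 3.20 d) | 1.00 equiv |
| remark | run made earlier | run made earlier | run made earlier | run made earlier | everything together in a closed stirred flask, run for 4.0 d | a single well-mixed tank run continuously and read at steady state, 4.0 d in it on average | all but second nucleophile at the start; second nucleophile goes in evenly over 3.20 d, the run ends at 4.0 d | all but first nucleophile at the start; first nucleophile goes in evenly over 3.20 d, the run ends at 4.0 d |
| time |  |  |  |  | 4.0 d |  | 4.0 d | 4.0 d |

- Wednesday's (time / d: target / %, substrate / %): 0.625: 10.0, 53.9; 1.25: 16.0, 33.5; 2.08: 20.7, 20.6; 2.50: 22.2, 16.4; 3.00: 24.0, 12.8; 4.00: 25.6, 8.0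
- Friday's (time / d: target / %, substrate / %): 0.333: 7.5, 70.1; 0.500: 9.0, 59.8; 0.833: 13.8, 45.5; 1.67: 21.4, 26.0; 2.50: 25.7, 16.5; 4.00: 29.9, 7.2
- Saturday's (time / d: target / %, substrate / %): 0.625: 8.2, 53.6; 1.25: 13.3, 34.6; 2.08: 15.8, 20.5; 2.50: 18.2, 16.1; 3.00: 19.3, 12.2; 4.00: 21.4, 8.0
- Thursday's (time / d: target / %, substrate / %): 0.333: 4.2, 70.0; 0.625: 7.3, 53.9; 1.04: 10.2, 39.1; 2.00: 13.4, 21.7; 4.00: 17.9, 7.8

(each reading ± 0.3 percentage points)

- the stated concentrations are those of everything mixed, before any reaction; amounts are the same in each set-up
- the feed brings no volume worth counting
- the earlier runs were made in a closed, stirred flask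

- the set-up with the highest amount of target at the outlet or at the end, in percent of the substrate put in ("none" if the first two lie within 2 percentage points) (maple / elm / alder / larch / none)
- amount of target at the outlet or at the end, in percent of the substrate put in, maple
- amount of target at the outlet or at the end, in percent of the substrate put in, elm
- amount of target at the outlet or at the end, in percent of the substrate put in, alder
- amount of target at the outlet or at the end, in percent of the substrate put in, larch

I treated the two nucleophiles as rivals for one species, so that the share of the capture going to target is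

share = s·c(first nucleophile) / [s·c(first nucleophile) + c(second nucleophile)]

Friday's and Saturday's final readings differ in the second nucleophile, which gives s:

ratio = 29.9% / 21.4% = 1.40

s = (1.5 − ratio × 0.67) / [(ratio − 1) × 0.90] = 1.58

This s, read from two scattered readings, is my selectivity factor, the ratio of the rate of capture by first nucleophile to that by second nucleophile at equal concentrations. Wednesday's reading then puts the captured share C at 43.6%, and C with s gives Thursday 18.1%, against the 17.9% read.

By about 0.917 d Wednesday's target had reached half its final reading, so I read a fed nucleophile at what has gone in by then: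

fed amount = charge × 0.917 d / 3.20 d

alder: 36.3%

larch: 12.6%

Alder's 36.3% is more than Wednesday's 25.6%, so I chose to feed the second nucleophile.

The forecast named alder, with 25.7% for maple, 24.2% for elm, 35.9% for alder and 14.1% for larch. Its ratio was 1.35, not my 1.58, and it said of alder that the second nucleophile “is scarce early, when flux is highest”.

The flasks gave 25.7% for maple, 24.2% for elm, 35.4% for alder and 14.1% for larch, and the best was alder.

    substrate ⇌ intermediate (K = 0.137, k = 0.0162 /h)
    first nucleophile + intermediate → target (k = 101 /M/h)
    second nucleophile + intermediate → other capture product (k = 69.2 /M/h)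
    2 substrate → homo dimer (k = 0.0686 /M/h)

In alder at 0.918 d, the intermediate fell back at 0.0054 of the rate at which it went on, and the step to target used it 3.8 times as fast as the step to other capture product. My s of 1.58 had given alder 36.3% against the 35.4% found, and for a neighbour of alder fed 2.50 equiv of second nucleophile it gives 29.0%, where that flask held 28.4%.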